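## Retrosynthetic overview

1. Target 26 ⇐ fluoride deprotection, Wittig methylenation of a 17-nor-16-ketone and thermodynamic reduction of a C2 ketone ⇐ 2-oxo-19,20-lactone 22 ⇐ amidyl-radical δ-lactonisation at C20 and carboxylate-directed γ-oxidation at C2 ⇐ ring-contracted diester 16.
2. 16 ⇐ photochemical Wolff ring contraction (C5 shifts from the carbonyl carbon C6 to the diazo carbon C7 of the kaurane) ⇐ diazo ketone 13 ⇐ formylation and diazo transfer on a 6-ketone ⇐ carboxylate-directed 19,6-lactonisation ⇐ steviol (1).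
3. Feature used: ring B of the gibberellane (C5, C6, C8, C9, C10) is the six-membered ring B of an ent-kaurane less one carbon. Steviol already has rings A, C and D (the bicyclo[3.2.1]octane C8, C9, C11–C16), the stereocentres C4, C5, C8, C9, C10 and C13, the 13-hydroxyl, and an axial C19 carboxyl on C4 that lies syn-axial to H-6α, H-2α and the C20 methyl (α = face of C19 and C20).
4. Ring order: rings A, C and D are inherited; ring B is re-formed in step 9 (six to five); the δ-lactone ring (C4, C19, O, C20, C10, C5) closes in step 14; C17 is taken off in step 2 and put back in step 17.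

Key step: step 9

Remark: the C16 methylene, allylic to the 13-oxygen and prone to halonium-triggered semipinacol shift and to epoxidation, is not expected to survive the manganese-oxo and iodine oxidants, so it is carried from step 2 to step 17 as the 17-nor-16-ketone or its dioxolane; ethyl formate (10) and 4-acetamidobenzenesulfonyl azide (12) are numbered as starting materials, all other chemicals are reagents.

## Route

Step 1
Reactants: 1 steviol
Product: 3 13-O-TBS-steviol, via bis-silyl compound 2 (not isolated)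
Conditions: TBSOTf (3 equiv), 2,6-lutidine, CH2Cl2, 0 °C → rt; then K2CO3, MeOH/THF/H2O, rt
Reagents that add atoms: tert-butyldimethylsilyl trifluoromethanesulfonate, CC(C)(C)[Si](C)(C)OS(=O)(=O)C(F)(F)F
Why: O-silylation with a silyl triflate and a hindered pyridine base protects the tertiary bridgehead alcohol, the silyl ester formed at C19 at the same time is removed by mild carbonate solvolysis, and the buffered medium avoids the acid-triggered rearrangement of rings C and D.

Step 2
Reactants: 3 13-O-TBS-steviol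
Product: 4 13-O-TBS-16-oxo-17-norsteviol
Conditions: O3, CH2Cl2/MeOH, −78 °C; then Me2S, −78 °C → rt
Reagents that add atoms: ozone, [O-][O+]=O
Why: Ozonolysis of the 1,1-disubstituted alkene, in which the primary ozonide should collapse in methanol to the ketone and formaldehyde O-oxide (trapped by the solvent, reduced by Me2S); the silyl ether blocks the α-ketol rearrangement of the 13-oxygenated norketone.

Step 3
Reactants: 4 13-O-TBS-16-oxo-17-norsteviol
Product: 5 13-O-TBS-16-oxo-17-nor-ent-kauran-19,6α-olide
Conditions: [Mn(OTf)2(L)] (2 mol %; L = C2-symmetric N,N'-bis[(5-triisopropylsilylpyridin-2-yl)methyl]-2,2'-bipyrrolidine, enantiomer chosen to give lactone 5), 30 % aq. H2O2 (slow addition), CF3CH2OH, 0 °C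
Reagents that add atoms: none
Why: Carboxylate-directed γ-C–H lactonisation (hydrogen abstraction by a carboxylate-bound manganese-oxo, then carboxylate rebound): the axial C19 carboxylate reaches the axial H-6α, the most compressed γ-hydrogen (syn-axial to C20 and C14), the chiral catalyst is the handle for favouring it over the other γ-methylene C2, the tether places the new C6–O bond on the α face, and the C16 ketone deactivates ring D.

Step 4
Reactants: 5 13-O-TBS-16-oxo-17-nor-ent-kauran-19,6α-olide
Product: 6 16,16-ethylenedioxy ketal of lactone 5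
Conditions: (Me3SiOCH2)2, Me3SiOTf (cat.), CH2Cl2, −78 → 0 °C; then pyridine, aq. NaHCO3
Reagents that add atoms: 1,2-bis(trimethylsilyloxy)ethane, C[Si](C)(C)OCCO[Si](C)(C)C
Why: Noyori ketalisation works on hindered ketones at low temperature without touching the silyl ether or the lactone, and the dioxolane masks C16 against the later formylation, photolysis and SmI2.

Step 5
Reactants: 6 16,16-ethylenedioxy ketal of lactone 5
Product: 8 allyl 6α-hydroxy ester, via potassium hydroxy-carboxylate 7 (not isolated)
Conditions: KOH (1.1 equiv), THF/MeOH/H2O, 60 °C; evaporate; allyl bromide, DMF, 0 °C → rt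
Reagents that add atoms: potassium hydroxide, [K+].[OH-]; allyl bromide, C=CCBr
Why: Saponification of the γ-lactone by acyl–oxygen cleavage (C6 configuration kept) followed by SN2 O-alkylation of the carboxylate; the hindered axial 6α-hydroxyl is not alkylated, and the allyl ester leaves C19 without O–H or N–H through the diazo ketone and ketene stages.

Step 6
Reactants: 8 allyl 6α-hydroxy ester
Product: 9 allyl 6-oxo ester
Conditions: Dess–Martin periodinane, NaHCO3, CH2Cl2, 0 °C → rt
Reagents that add atoms: none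
Why: Dess–Martin oxidation of the hindered axial secondary alcohol under buffered conditions, fast enough to outrun relactonisation; the trans A/B fusion at C5 is the stable one next to the ketone.

Step 7
Reactants: 9 allyl 6-oxo ester; 10 ethyl formate
Product: 11 allyl 7-(hydroxymethylene)-6-oxo ester
Conditions: NaH, EtOH (cat.), THF, 0 °C → rt; then AcOH
Reagents that add atoms: none
Why: Claisen formylation, reversible and driven to C7 because only the C7 methylene can give the stabilised enolate of a hydroxymethylene ketone (C5 is a methine, C16 is masked).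

Step 8
Reactants: 11 allyl 7-(hydroxymethylene)-6-oxo ester; 12 4-acetamidobenzenesulfonyl azide
Product: 13 allyl 7-diazo-6-oxo ester
Conditions: Et3N, CH3CN, 0 °C → rt
Reagents that add atoms: none
Why: Regitz deformylative diazo transfer, in which the sulfonyl azide adds to the enolate and the triazoline fragments with loss of the N-formyl sulfonamide.

Step 9
Reactants: 13 allyl 7-diazo-6-oxo ester
Product: 16 19-allyl 7-(2-trimethylsilylethyl) 13-O-TBS-16,16-ethylenedioxy-17-nor-ent-gibberellane-7,19-dioate, via ketene 14 (not isolated), via 6-epi diester 15 (not isolated)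
Conditions: hν (365 nm), Me3SiCH2CH2OH (20 equiv), THF, 0 °C → rt; then NaN(SiMe3)2 (0.3 equiv), 40 °C
Reagents that add atoms: 2-(trimethylsilyl)ethanol, C[Si](C)(C)CCO
Why: Light expels N2 from the cyclic diazo ketone and, in concert, the bond from C5 to the carbonyl carbon (kaurane C6) shifts to the diazo carbon (kaurane C7) with retention at C5, giving ketene 14 exocyclic to the new ring, to which the alcohol adds before the ester enol tautomerises. The closest known reaction type is the photochemical Wolff ring contraction of cyclic 2-diazo ketones to cyclopentane carboxylic esters. Ring B of the gibberellane (C5, C6, C8, C9, C10) is therefore closed not by a cyclisation but by a 1,2-alkyl shift that contracts the six-membered ring by one atom, and the former carbonyl carbon becomes the ester carbon C7. The one new stereocentre, C6, is set under thermodynamic control: kinetic protonation of the enol from the more open β face should give mainly the 6-epimer 15, and the catalytic alkoxide (the alkoxide of the ester alcohol, so no transesterification) should equilibrate it to 16, with C7 trans to C4 on ring B. The step needs rearrangement to win over O–H insertion and hydride shift, which is secured because the carbene carbon is flanked by the quaternary C8, the acyl carbon carries only C5 as migrating group, and the ring locks the diazo ketone in the s-cis geometry of the concerted pathway. No other stereocentre is touched.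

Step 10
Reactants: 16 19-allyl 7-(2-trimethylsilylethyl) diester
Product: 17 7-(2-trimethylsilylethyl) ester 19-acid
Conditions: Pd(PPh3)4 (5 mol %), morpholine, THF, rt
Reagents that add atoms: none
Why: Tsuji–Trost deallylation with zerovalent palladium and morpholine as allyl acceptor; cleavage is at the allyl C–O bond, so the hindrance of the C19 carboxyl does not matter and the other ester, ketal and silyl ether are untouched.

Step 11
Reactants: 17 7-(2-trimethylsilylethyl) ester 19-acid
Product: 18 19,2α-lactone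
Conditions: [Mn(OTf)2(L)] (2 mol %; L = (S,S)-N,N'-bis[(5-triisopropylsilylpyridin-2-yl)methyl]-2,2'-bipyrrolidine, or its antipode), 30 % aq. H2O2 (slow addition), CF3CH2OH, 0 °C
Reagents that add atoms: none
Why: The same carboxylate-directed manganese-catalysed γ-C–H lactonisation as in step 3: the only γ-hydrogens are the axial H-2α, syn to C19, and H-6, which the C7 ester deactivates towards the electrophilic oxidant, so the lactone should form at C2 with the oxygen α (set by the tether), while trifluoroethanol hydrogen-bonds to the dioxolane oxygens and protects their α-C–H bonds.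

Step 12
Reactants: 18 19,2α-lactone
Product: 19 2α-hydroxy 19-carboxamide
Conditions: AlMe3, NH3, CH2Cl2, 0 → 40 °C; then aq. potassium sodium tartrate (KNaC4H4O6)
Reagents that add atoms: ammonia, N
Why: Weinreb aminolysis with dimethylaluminium amide opens the bridged γ-lactone to the primary amide and the axial 2α-alcohol (C2 configuration kept); the lactone should react before the hindered C7 ester.

Step 13
Reactants: 19 2α-hydroxy 19-carboxamide
Product: 20 2-oxo 19-carboxamide
Conditions: Dess–Martin periodinane, NaHCO3, CH2Cl2, rt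
Reagents that add atoms: none
Why: Dess–Martin oxidation of the hindered axial alcohol; the ketone removes every hydrogen from C2, so that the nitrogen radical of the next step can only reach C20.

Step 14
Reactants: 20 2-oxo 19-carboxamide
Product: 22 2-oxo-19,20-lactone, via imino-lactone 21 (not isolated)
Conditions: PhI(OAc)2, I2, CH2Cl2, hν (visible, tungsten lamp), rt; then aq. Na2S2O3; THF/H2O, AcOH (cat.), rt
Reagents that add atoms: water, O
Why: Suárez variant of the Hofmann–Löffler–Freytag reaction on a primary amide: the N-iodoamide gives an amidyl radical, 1,6-hydrogen transfer from the syn-axial C20 methyl, iodination, and displacement of the oxidised iodide by the amide oxygen, the imino-lactone being hydrolysed in the work-up; C2 has no hydrogen and H-6 is polarity-mismatched.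

Step 15
Reactants: 22 2-oxo-19,20-lactone
Product: 23 2β-hydroxy-19,20-lactone
Conditions: SmI2 (2.5 equiv), THF, H2O (20 equiv), 0 °C
Reagents that add atoms: none
Why: Single-electron (dissolving-metal type) ketone reduction should give the thermodynamically preferred alcohol, here the equatorial 2β-alcohol pointing away from the lactone bridge of the bicyclo[3.3.1] system, the epimer that hydride attack from the open face would not give; esters, the ketal and (short time, limited water) the lactone are not reduced.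

Step 16
Reactants: 23 2β-hydroxy-19,20-lactone
Product: 24 2β-hydroxy-16-oxo-17-nor-19,20-lactone 13-O-TBS ether 7-(2-trimethylsilylethyl) ester
Conditions: 1 M aq. HCl, THF, 40 °C
Reagents that add atoms: water, O
Why: Acid-catalysed ketal hydrolysis; the tertiary silyl ether, the silylethyl ester and the δ-lactone tolerate dilute aqueous acid.

Step 17
Reactants: 24 2β-hydroxy-16-oxo-17-nor-19,20-lactone 13-O-TBS ether 7-(2-trimethylsilylethyl) ester
Product: 25 13-O-TBS ether 7-(2-trimethylsilylethyl) ester of the target gibberellin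
Conditions: Ph3PCH3Br, KOtBu, THF, 0 °C → rt
Reagents that add atoms: methyltriphenylphosphonium bromide, C[P+](c1ccccc1)(c1ccccc1)c1ccccc1.[Br-]
Why: Wittig methylenation of the 17-nor-16-ketone, the standard way of restoring C17 in gibberellins; excess ylide covers the free 2β-hydroxyl, lactone and ester carbonyls should not react, and the silyl ether prevents the α-ketol rearrangement under base.

Step 18
Reactants: 25 13-O-TBS ether 7-(2-trimethylsilylethyl) ester of the target gibberellin
Product: 26 target gibberellin (2β,13-dihydroxy 19,20-lactone 7-acid)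
Conditions: Bu4NF, THF, rt → 50 °C; then dilute aq. HCl to pH 3
Reagents that add atoms: none
Why: Fluoride cleaves the tertiary silyl ether and fragments the 2-(trimethylsilyl)ethyl ester (β-elimination to ethylene and Me3SiF) in one operation, without acid that could rearrange the 13-hydroxy-16-ene; a lactone opened by adventitious hydroxide recloses on acidification.

## Compound list

1 | steviol (ent-13-hydroxykaur-16-en-19-oic acid) | C=C1C[C@]23C[C@@]1(O)CC[C@H]2[C@]1(C)CCC[C@@](C)(C(=O)O)[C@H]1CC3 | starting material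
2 | tert-butyldimethylsilyl 13-O-TBS-steviolate (silyl ester and silyl ether) | C=C1C[C@]23C[C@@]1(O[Si](C)(C)C(C)(C)C)CC[C@H]2[C@]1(C)CCC[C@@](C)(C(=O)O[Si](C)(C)C(C)(C)C)[C@H]1CC3 | intermediate (not isolated)
3 | 13-O-TBS-steviol | C=C1C[C@]23C[C@@]1(O[Si](C)(C)C(C)(C)C)CC[C@H]2[C@]1(C)CCC[C@@](C)(C(=O)O)[C@H]1CC3 | intermediate
4 | 13-O-TBS-16-oxo-17-norsteviol (16-ketone in place of the methylene) | O=C1C[C@]23C[C@@]1(O[Si](C)(C)C(C)(C)C)CC[C@H]2[C@]1(C)CCC[C@@](C)(C(=O)O)[C@H]1CC3 | intermediate
5 | 13-O-TBS-16-oxo-17-nor-ent-kauran-19,6α-olide (γ-lactone C19–O–C6, oxygen on the face of C19 and C20) | O=C1C[C@]23C[C@@]1(O[Si](C)(C)C(C)(C)C)CC[C@H]2[C@]1(C)CCC[C@@](C)(C(=O)O4)[C@H]1[C@@H]4C3 | intermediate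
6 | 16,16-ethylenedioxy ketal of lactone 5 | O1CCOC12C[C@]34C[C@@]2(O[Si](C)(C)C(C)(C)C)CC[C@H]3[C@]2(C)CCC[C@@](C)(C(=O)O5)[C@H]2[C@@H]5C4 | intermediate
7 | potassium 6α-hydroxy-16,16-ethylenedioxy-13-O-TBS-17-nor-ent-kauran-19-oate | O1CCOC12C[C@]34C[C@@]2(O[Si](C)(C)C(C)(C)C)CC[C@H]3[C@]2(C)CCC[C@@](C)(C(=O)[O-])[C@H]2[C@@H](O)C4.[K+] | intermediate (not isolated)
8 | allyl 6α-hydroxy-16,16-ethylenedioxy-13-O-TBS-17-nor-ent-kauran-19-oate | O1CCOC12C[C@]34C[C@@]2(O[Si](C)(C)C(C)(C)C)CC[C@H]3[C@]2(C)CCC[C@@](C)(C(=O)OCC=C)[C@H]2[C@@H](O)C4 | intermediate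
9 | allyl 6-oxo-16,16-ethylenedioxy-13-O-TBS-17-nor-ent-kauran-19-oate | O1CCOC12C[C@]34C[C@@]2(O[Si](C)(C)C(C)(C)C)CC[C@H]3[C@]2(C)CCC[C@@](C)(C(=O)OCC=C)[C@H]2C(=O)C4 | intermediate
10 | ethyl formate | CCOC=O | starting material
11 | allyl (Z)-7-(hydroxymethylene)-6-oxo-16,16-ethylenedioxy-13-O-TBS-17-nor-ent-kauran-19-oate | O1CCOC12C[C@]34C[C@@]2(O[Si](C)(C)C(C)(C)C)CC[C@H]3[C@]2(C)CCC[C@@](C)(C(=O)OCC=C)[C@H]2C(=O)/C4=C\O | intermediate
12 | 4-acetamidobenzenesulfonyl azide | CC(=O)Nc1ccc(cc1)S(=O)(=O)N=[N+]=[N-] | starting material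
13 | allyl 7-diazo-6-oxo-16,16-ethylenedioxy-13-O-TBS-17-nor-ent-kauran-19-oate (Wolff precursor) | O1CCOC12C[C@]34C[C@@]2(O[Si](C)(C)C(C)(C)C)CC[C@H]3[C@]2(C)CCC[C@@](C)(C(=O)OCC=C)[C@H]2C(=O)C4=[N+]=[N-] | intermediate
14 | ring-contracted ketene (gibberellane, C6=C7=O, 19-allyl ester) | O1CCOC12C[C@]34C[C@@]2(O[Si](C)(C)C(C)(C)C)CC[C@H]3[C@]2(C)CCC[C@@](C)(C(=O)OCC=C)[C@H]2C4=C=O | intermediate (not isolated)
15 | 6-epimer of diester 16 (C7 cis to C4 on ring B) | O1CCOC12C[C@]34C[C@@]2(O[Si](C)(C)C(C)(C)C)CC[C@H]3[C@]2(C)CCC[C@@](C)(C(=O)OCC=C)[C@H]2[C@H]4C(=O)OCC[Si](C)(C)C | intermediate (not isolated)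
16 | 19-allyl 7-[2-(trimethylsilyl)ethyl] 13-O-TBS-16,16-ethylenedioxy-17-nor-ent-gibberellane-7,19-dioate (Wolff product; methyl groups on C4 and C10, C7 ester trans to C4 on ring B) | O1CCOC12C[C@]34C[C@@]2(O[Si](C)(C)C(C)(C)C)CC[C@H]3[C@]2(C)CCC[C@@](C)(C(=O)OCC=C)[C@H]2[C@@H]4C(=O)OCC[Si](C)(C)C | intermediate
17 | 13-O-TBS-16,16-ethylenedioxy-17-nor-ent-gibberellane-7,19-dioic acid 7-[2-(trimethylsilyl)ethyl] ester (free C19 acid) | O1CCOC12C[C@]34C[C@@]2(O[Si](C)(C)C(C)(C)C)CC[C@H]3[C@]2(C)CCC[C@@](C)(C(=O)O)[C@H]2[C@@H]4C(=O)OCC[Si](C)(C)C | intermediate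
18 | 19,2α-lactone of the 2α-hydroxy derivative of 17 | O1CCOC12C[C@]34C[C@@]2(O[Si](C)(C)C(C)(C)C)CC[C@H]3[C@]2(C)C[C@@H]5C[C@@](C)(C(=O)O5)[C@H]2[C@@H]4C(=O)OCC[Si](C)(C)C | intermediate
19 | 2α-hydroxy 19-carboxamide (7-silylethyl ester, 13-O-TBS, 16-ketal) | O1CCOC12C[C@]34C[C@@]2(O[Si](C)(C)C(C)(C)C)CC[C@H]3[C@]2(C)C[C@@H](O)C[C@@](C)(C(N)=O)[C@H]2[C@@H]4C(=O)OCC[Si](C)(C)C | intermediate
20 | 2-oxo 19-carboxamide (7-silylethyl ester, 13-O-TBS, 16-ketal) | O1CCOC12C[C@]34C[C@@]2(O[Si](C)(C)C(C)(C)C)CC[C@H]3[C@]2(C)CC(=O)C[C@@](C)(C(N)=O)[C@H]2[C@@H]4C(=O)OCC[Si](C)(C)C | intermediate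
21 | 2-oxo 19,20-imino-lactone (C19(=NH)–O–C20) | O1CCOC12C[C@]34C[C@@]2(O[Si](C)(C)C(C)(C)C)CC[C@H]3[C@]25COC(=N)[C@](C)(CC(=O)C2)[C@H]5[C@@H]4C(=O)OCC[Si](C)(C)C | intermediate (not isolated)
22 | 2-oxo-19,20-lactone (7-silylethyl ester, 13-O-TBS, 16-ketal) | O1CCOC12C[C@]34C[C@@]2(O[Si](C)(C)C(C)(C)C)CC[C@H]3[C@]25COC(=O)[C@](C)(CC(=O)C2)[C@H]5[C@@H]4C(=O)OCC[Si](C)(C)C | intermediate
23 | 2β-hydroxy-19,20-lactone (7-silylethyl ester, 13-O-TBS, 16-ketal) | O1CCOC12C[C@]34C[C@@]2(O[Si](C)(C)C(C)(C)C)CC[C@H]3[C@]25COC(=O)[C@](C)(C[C@@H](O)C2)[C@H]5[C@@H]4C(=O)OCC[Si](C)(C)C | intermediate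
24 | 2β-hydroxy-16-oxo-17-nor-19,20-lactone 13-O-TBS ether 7-[2-(trimethylsilyl)ethyl] ester | O=C1C[C@]23C[C@@]1(O[Si](C)(C)C(C)(C)C)CC[C@H]2[C@]12COC(=O)[C@](C)(C[C@@H](O)C1)[C@H]2[C@@H]3C(=O)OCC[Si](C)(C)C | intermediate
25 | 13-O-TBS ether 7-[2-(trimethylsilyl)ethyl] ester of the target gibberellin | C=C1C[C@]23C[C@@]1(O[Si](C)(C)C(C)(C)C)CC[C@H]2[C@]12COC(=O)[C@](C)(C[C@@H](O)C1)[C@H]2[C@@H]3C(=O)OCC[Si](C)(C)C | intermediate
26 | target gibberellin: 2β,13-dihydroxy-19,20-lactone 7-acid (ent-2α,13,20-trihydroxygibberell-16-ene-7,19-dioic acid 19,20-lactone) | C=C1C[C@]23C[C@@]1(O)CC[C@H]2[C@]12COC(=O)[C@](C)(C[C@@H](O)C1)[C@H]2[C@@H]3C(=O)O | target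

## Step count and risks

Total step count: 18. Longest linear sequence: 18 steps (steviol 1 to target 26).

Steps most likely to fail, in order:

Step 3. The bound oxidant may abstract hydrogen at the other γ-methylene (C2) instead of C6, or the directing effect may be lost and ring C–H bonds oxidised at random. Fallback: replace the metal-oxo by a nitrogen-radical chain. Setting out from keto acid 4, 1-chloro-N,N,2-trimethylprop-1-en-1-amine in CH2Cl2 gives the 19-acid chloride F1, which is treated in the same flask with ammonia to give the primary 19-amide F2. PhI(OAc)2 and I2 under visible light then generate the amidyl radical, which should take the strain-activated axial H-6α by 1,5-transfer. Ring closure gives the 19,6α-imino-lactone F3, which is hydrolysed in the aqueous work-up, and the route is rejoined at lactone 5.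

Step 14. The γ-keto amide may close to a bridged hydroxy-lactam or be iodinated next to the C2 ketone, so that the N-iodoamide chain is diverted, and 1,6-hydrogen transfer from a methyl group is intrinsically slow. Fallback: carry C2 at the alcohol level, where its only hydrogen is equatorial and out of reach, and oxidise after the lactone is in place. Setting out from hydroxy amide 19, N-(trimethylsilyl)imidazole in CH2Cl2 silylates the hindered axial hydroxyl and gives the 2α-trimethylsilyloxy 19-carboxamide F4. PhI(OAc)2 and I2 under visible light, buffered with NaHCO3, give the 2α-trimethylsilyloxy 19,20-imino-lactone F5. The mildly acidic aqueous work-up hydrolyses it and removes the silyl group, giving the 2α-hydroxy-19,20-lactone F6. Dess–Martin oxidation then comes back to the route at ketone 22.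

Step 11. In a substrate now carrying five functional groups the oxidant may attack the dioxolane or the silyl-bearing carbons, or the ketal may be lost in the protic fluorinated solvent. Fallback: amidyl-radical lactonisation. Setting out from acid 17, 1-chloro-N,N,2-trimethylprop-1-en-1-amine gives the 19-acid chloride F7, and ammonia then gives the 19-carboxamide F8. PhI(OAc)2 and I2 under visible light then effect 1,5-hydrogen transfer from the axial H-2α and closure to the 19,2α-imino-lactone F9, whose hydrolysis in the work-up comes back to the route at lactone 18.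

Further compounds
F1 | step 3 | 13-O-TBS-16-oxo-17-nor-ent-kauran-19-oyl chloride | O=C1C[C@]23C[C@@]1(O[Si](C)(C)C(C)(C)C)CC[C@H]2[C@]1(C)CCC[C@@](C)(C(=O)Cl)[C@H]1CC3
F2 | step 3 | 13-O-TBS-16-oxo-17-nor-ent-kauran-19-amide | O=C1C[C@]23C[C@@]1(O[Si](C)(C)C(C)(C)C)CC[C@H]2[C@]1(C)CCC[C@@](C)(C(N)=O)[C@H]1CC3
F3 | step 3 | 19,6α-imino-lactone of the 16-oxo series | O=C1C[C@]23C[C@@]1(O[Si](C)(C)C(C)(C)C)CC[C@H]2[C@]1(C)CCC[C@@](C)(C(=N)O4)[C@H]1[C@@H]4C3
F4 | step 14 | 2α-trimethylsilyloxy 19-carboxamide | O1CCOC12C[C@]34C[C@@]2(O[Si](C)(C)C(C)(C)C)CC[C@H]3[C@]2(C)C[C@@H](O[Si](C)(C)C)C[C@@](C)(C(N)=O)[C@H]2[C@@H]4C(=O)OCC[Si](C)(C)C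
F5 | step 14 | 2α-trimethylsilyloxy 19,20-imino-lactone | O1CCOC12C[C@]34C[C@@]2(O[Si](C)(C)C(C)(C)C)CC[C@H]3[C@]25COC(=N)[C@](C)(C[C@H](O[Si](C)(C)C)C2)[C@H]5[C@@H]4C(=O)OCC[Si](C)(C)C
F6 | step 14 | 2α-hydroxy-19,20-lactone | O1CCOC12C[C@]34C[C@@]2(O[Si](C)(C)C(C)(C)C)CC[C@H]3[C@]25COC(=O)[C@](C)(C[C@H](O)C2)[C@H]5[C@@H]4C(=O)OCC[Si](C)(C)C
F7 | step 11 | 19-acid chloride of 17 | O1CCOC12C[C@]34C[C@@]2(O[Si](C)(C)C(C)(C)C)CC[C@H]3[C@]2(C)CCC[C@@](C)(C(=O)Cl)[C@H]2[C@@H]4C(=O)OCC[Si](C)(C)C
F8 | step 11 | 19-carboxamide of 17 | O1CCOC12C[C@]34C[C@@]2(O[Si](C)(C)C(C)(C)C)CC[C@H]3[C@]2(C)CCC[C@@](C)(C(N)=O)[C@H]2[C@@H]4C(=O)OCC[Si](C)(C)C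
F9 | step 11 | 19,2α-imino-lactone | O1CCOC12C[C@]34C[C@@]2(O[Si](C)(C)C(C)(C)C)CC[C@H]3[C@]2(C)C[C@@H]5C[C@@](C)(C(=N)O5)[C@H]2[C@@H]4C(=O)OCC[Si](C)(C)C
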